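**Retrosynthetic overview**
1. The target is a 6,8-dioxabicyclo[3.2.2]nonan-7-one (C1 carries the acetoxypentenyl chain, C2 the hydroxyl, C5 the methyl, C9 the hydroxypentenyl chain). The lactone bond O6–C5 is made last, by Markovnikov hydroacyloxylation of a 6-methylideneoxepane-2-carboxylic acid.
2. Key disconnection: O8–C1 and C9–C5, i.e. the whole oxepane ring (O8, C9, C5, C4, C3, C2, C1), back to aldehyde 5 (C9 and O8, from nerol) and the epoxy silyl ether 18.
3. Enabling feature: C1, C2 and the lactone carbon C7 form a masked 2,3-epoxy-1-ol (C7 at the CH2O level). The CH2O–Si group on C1 ferries the aldehyde oxygen onto C1 through a temporary 1,3-dioxolane (inversion at C1, oxygen released on C2), and the oxocarbenium ion then formed at C9 lies within 7-exo reach of the 2-silylalkene carbon C5.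
4. 18 comes from a Z-selective Wittig union of an α-silyloxy ketone with a 2-silylalkenyl ylide, then Sharpless epoxidation; the two side-chain (Z)-alkenes come from nerol and from a Still–Gennari olefination.
5. Ring order: oxirane → temporary dioxolane → oxepane → dioxanone lactone (bicycle) → deprotection.

Key step: step 13

Remark: 2-[(tert-butyldimethylsilyl)oxy]-N-methoxy-N-methylacetamide (9) is taken as purchasable; otherwise it is two routine steps from methyl glycolate.

Step 1
Reactants: 1 nerol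
Product: 2 tert-butyl{[(2Z)-3,7-dimethylocta-2,6-dien-1-yl]oxy}diphenylsilane
Conditions: t-BuPh2SiCl, imidazole, DMF, 0 °C → rt
Reagents that add atoms: tert-butyl(chloro)diphenylsilane, CC(C)(C)[Si](Cl)(c1ccccc1)c1ccccc1
Why: Imidazole-mediated silyl ether formation at the primary allylic alcohol; the robust silyl group is chosen to outlast the later silyl triflate, hydride and oxidation steps.

Step 2
Reactants: 2 neryl silyl ether
Product: 3 tert-butyl{[(2Z)-5-(3,3-dimethyloxiran-2-yl)-3-methylpent-2-en-1-yl]oxy}diphenylsilane (racemic)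
Conditions: mCPBA, NaHCO3, CH2Cl2, −20 °C
Reagents that add atoms: 3-chloroperoxybenzoic acid, OOC(=O)c1cccc(Cl)c1
Why: Prilezhaev epoxidation should favour the distal, more electron-rich trisubstituted alkene because the 2,3-alkene is deactivated by the allylic silyloxy group; the racemic epoxide centre is destroyed in step 3.

Step 3
Reactants: 3 terminal epoxide
Product: 5 (4Z)-6-[(tert-butyldiphenylsilyl)oxy]-4-methylhex-4-enal, via vicinal diol 4 (not isolated)
Conditions: H5IO6, THF/H2O, 0 °C → rt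
Reagents that add atoms: water, O
Why: Acid-promoted epoxide hydrolysis followed by Malaprade glycol cleavage in the same flask excises acetone and leaves the (Z)-alkene untouched.

Step 4
Reactants: 6 5-chloropent-1-yne
Product: 7 (5-chloropent-1-en-2-yl)triethylsilane
Conditions: Et3SiH, [Cp*Ru(MeCN)3]PF6 (1 mol %), CH2Cl2, 0 °C → rt
Reagents that add atoms: triethylsilane, CC[SiH](CC)CC
Why: Ruthenium-catalysed hydrosilylation of a terminal alkyne is Markovnikov-selective and gives the 2-silyl-1-alkene needed later as ipso-nucleophile; the alkyl chloride is inert.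

Step 5
Reactants: 7 chloro vinylsilane
Product: 8 triphenyl[4-(triethylsilyl)pent-4-en-1-yl]phosphonium iodide
Conditions: PPh3, NaI, MeCN, reflux
Reagents that add atoms: triphenylphosphine, c1ccc(cc1)P(c1ccccc1)c1ccccc1; sodium iodide, [Na+].[I-]
Why: In situ Finkelstein exchange followed by SN2 quaternisation of the phosphine gives the Wittig salt.

Step 6
Reactants: 9 2-[(tert-butyldimethylsilyl)oxy]-N-methoxy-N-methylacetamide
Product: 10 1-[(tert-butyldimethylsilyl)oxy]hex-5-en-2-one
Conditions: but-3-en-1-ylmagnesium bromide, THF, 0 °C; aq. NH4Cl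
Reagents that add atoms: but-3-en-1-ylmagnesium bromide, C=CCC[Mg]Br
Why: Weinreb ketone synthesis; the chelated tetrahedral intermediate prevents over-addition.

Step 7
Reactants: 10 hexenone
Product: 12 5-[(tert-butyldimethylsilyl)oxy]-4-oxopentanal, via ozonide 11 (not isolated)
Conditions: O3, CH2Cl2, −78 °C; then PPh3, −78 °C → rt
Reagents that add atoms: ozone, [O-][O+]=O
Why: Ozonolysis with reductive work-up cleaves the only alkene; the 1,4-keto aldehyde is used without delay.

Step 8
Reactants: 12 keto aldehyde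
Product: 13 methyl (2Z)-7-[(tert-butyldimethylsilyl)oxy]-2-methyl-6-oxohept-2-enoate
Conditions: methyl 2-[bis(2,2,2-trifluoroethoxy)phosphoryl]propanoate, KN(SiMe3)2, 18-crown-6, THF, −78 °C
Reagents that add atoms: methyl 2-[bis(2,2,2-trifluoroethoxy)phosphoryl]propanoate, COC(=O)C(C)P(=O)(OCC(F)(F)F)OCC(F)(F)F
Why: Still–Gennari olefination; the phosphonate anion should react with the aldehyde and not the ketone at −78 °C and give the (Z)-enoate, which fixes the geometry of the later allylic acetate.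

Step 9
Reactants: 8 phosphonium iodide; 13 keto enoate
Product: 15 methyl (2Z,6Z)-6-{[(tert-butyldimethylsilyl)oxy]methyl}-2-methyl-10-(triethylsilyl)undeca-2,6,10-trienoate, via phosphorus ylide 14 (not isolated)
Conditions: NaN(SiMe3)2, THF, −78 → 0 °C; then 13, −78 °C → rt
Reagents that add atoms: none
Why: Wittig olefination of an α-oxygenated ketone with a non-stabilised ylide, a combination known to place the oxygenated CH2 cis to the new alkyl chain, should give the (6Z)-alkene; the hindered enoate is expected to be spared at low temperature.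

Step 10
Reactants: 15 silyl ether
Product: 16 methyl (2Z,6Z)-6-(hydroxymethyl)-2-methyl-10-(triethylsilyl)undeca-2,6,10-trienoate
Conditions: HF·pyridine, pyridine, THF, 0 °C
Reagents that add atoms: none
Why: Fluoride cleavage of the primary tert-butyldimethylsilyl ether; the C(sp2)–Si bond and the ester are stable to buffered HF.

Step 11
Reactants: 16 (Z)-allylic alcohol
Product: 17 methyl (2Z)-5-{(2R,3S)-2-(hydroxymethyl)-3-[3-(triethylsilyl)but-3-en-1-yl]oxiran-2-yl}-2-methylpent-2-enoate
Conditions: Ti(OiPr)4, D-(−)-diisopropyl tartrate, t-BuOOH, 4 Å MS, CH2Cl2, −20 °C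
Reagents that add atoms: tert-butyl hydroperoxide, CC(C)(C)OO
Why: Sharpless asymmetric epoxidation of the only allylic alcohol; with D-(−)-tartrate the (Z)-alkene should give the (2R,3S)-epoxy alcohol, which sets under reagent control the two centres that become C1 and C2 of the bicycle.

Step 12
Reactants: 17 epoxy alcohol
Product: 18 methyl (2Z)-2-methyl-5-{(2R,3S)-3-[3-(triethylsilyl)but-3-en-1-yl]-2-{[(triethylsilyl)oxy]methyl}oxiran-2-yl}pent-2-enoate
Conditions: Et3SiCl, imidazole, CH2Cl2, 0 °C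
Reagents that add atoms: chlorotriethylsilane, CC[Si](Cl)(CC)CC
Why: Imidazole-mediated silylation gives the triethylsilyl ether that acts as oxygen donor toward the aldehyde in step 13.

Step 13
Reactants: 18 epoxy silyl ether; 5 aldehyde
Product: 20 methyl (2Z)-5-[(2S,3S,7S)-7-{(3Z)-5-[(tert-butyldiphenylsilyl)oxy]-3-methylpent-3-en-1-yl}-6-methylidene-3-[(triethylsilyl)oxy]-2-{[(triethylsilyl)oxy]methyl}oxepan-2-yl]-2-methylpent-2-enoate, via dioxolane acetal 19 (not isolated)
Conditions: Et3SiOTf (0.3 equiv), 2,6-di-tert-butyl-4-methylpyridine (0.4 equiv), 4 Å MS, CH2Cl2, −78 → −30 °C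
Reagents that add atoms: none
Why: Proposed new method: Et3SiOTf activates aldehyde 5, the silyl ether oxygen of 18 adds to give an O-silyl hemiacetal, and its oxygen opens the silyl-activated epoxide at the tertiary carbon (5-exo-tet, inversion) to give dioxolane 19 with the C3 oxygen silylated; silylation of the less hindered ring oxygen of 19 then unveils the oxocarbenium ion at the former aldehyde carbon, which is captured by the silicon-bearing carbon of the 2-silylalkene with loss of Et3SiOTf, so the promoter is regenerated and no by-product forms. The closest known reaction types are the Lewis-acid conversion of 2,3-epoxy alcohol derivatives into cyclic acetals by delivery of a carbonyl oxygen to C2, and the vinylsilane-terminated cyclisation of oxocarbenium ions to alkylidene oxacycles (related to the intramolecular silyl-modified Sakurai reaction run with silyl ethers and a silyl triflate); merging them into one annulation of an aldehyde is the unprecedented part. Ring closures: the temporary dioxolane by 5-exo-tet, the oxepane (ring O–C2 and C6–C7 bonds) by 7-exo ipso attack favoured by the β-silicon effect over 8-endo attack through the CH2 terminus. Stereocentres: C2 is fixed by stereospecific backside opening of the (2R,3S)-epoxide, C3 is carried over unchanged, and C7 should be set in the C–C closure through the (E)-oxocarbenium ion with the nucleophile entering anti to the departing CH2O–Si oxygen, which puts the C7 chain cis to the C2 pentenyl chain (7S). Selectivity needed: opening at the tertiary epoxide carbon (secured by the five-membered tether), ionisation of 19 toward the oxocarbenium ion on the ring oxygen (the alternative needs an eight-membered closure), and no competing π-nucleophile (the enoate is electron-poor and the aldehyde's own alkene could close only by 5-endo attack).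

Step 14
Reactants: 20 oxepane ester
Product: 21 (2Z)-5-[(2S,3S,7S)-7-{(3Z)-5-[(tert-butyldiphenylsilyl)oxy]-3-methylpent-3-en-1-yl}-6-methylidene-3-[(triethylsilyl)oxy]-2-{[(triethylsilyl)oxy]methyl}oxepan-2-yl]-2-methylpent-2-en-1-ol
Conditions: i-Bu2AlH, CH2Cl2, −78 °C; aq. KNaC4H4O6
Reagents that add atoms: none
Why: 1,2-Reduction of the only carbonyl group (the enoate) gives the (Z)-allylic alcohol without touching silyl ethers or alkenes.

Step 15
Reactants: 21 allylic alcohol
Product: 22 (2Z)-5-[(2S,3S,7S)-7-{(3Z)-5-[(tert-butyldiphenylsilyl)oxy]-3-methylpent-3-en-1-yl}-6-methylidene-3-[(triethylsilyl)oxy]-2-{[(triethylsilyl)oxy]methyl}oxepan-2-yl]-2-methylpent-2-en-1-yl acetate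
Conditions: Ac2O, pyridine, DMAP (cat.), CH2Cl2, 0 °C
Reagents that add atoms: acetic anhydride, CC(=O)OC(C)=O
Why: DMAP-catalysed acetylation of the only free hydroxyl installs the acetate of the target.

Step 16
Reactants: 22 bis(triethylsilyl) ether
Product: 23 (2Z)-5-[(2R,3S,7S)-7-{(3Z)-5-[(tert-butyldiphenylsilyl)oxy]-3-methylpent-3-en-1-yl}-2-formyl-6-methylidene-3-[(triethylsilyl)oxy]oxepan-2-yl]-2-methylpent-2-en-1-yl acetate
Conditions: (COCl)2, DMSO, CH2Cl2, −78 → −35 °C; then Et3N, −78 °C → rt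
Reagents that add atoms: none
Why: Swern oxidation applied directly to a primary triethylsilyl ether: the chlorosulfonium reagent cleaves and oxidises the primary silyl ether in situ, while the hindered secondary silyl ether is expected to persist.

Step 17
Reactants: 23 aldehyde
Product: 24 (2R,3S,7S)-2-[(3Z)-5-(acetyloxy)-4-methylpent-3-en-1-yl]-7-{(3Z)-5-[(tert-butyldiphenylsilyl)oxy]-3-methylpent-3-en-1-yl}-6-methylidene-3-[(triethylsilyl)oxy]oxepane-2-carboxylic acid
Conditions: NaClO2, NaH2PO4, 2-methylbut-2-ene, t-BuOH/H2O, 0 °C → rt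
Reagents that add atoms: sodium chlorite, [Na+].[O-]Cl=O
Why: Pinnick oxidation of the non-enolisable α-alkoxy aldehyde, with 2-methylbut-2-ene trapping HOCl so that the alkenes survive.

Step 18
Reactants: 24 methylidene acid
Product: 25 (2Z)-5-[(1R,2S,5R,9S)-9-{(3Z)-5-[(tert-butyldiphenylsilyl)oxy]-3-methylpent-3-en-1-yl}-5-methyl-7-oxo-2-[(triethylsilyl)oxy]-6,8-dioxabicyclo[3.2.2]nonan-1-yl]-2-methylpent-2-en-1-yl acetate
Conditions: [N,N′-bis(3,5-di-tert-butylsalicylidene)-1,2-cyclohexanediaminato]cobalt (5 mol %), 1-fluoro-2,4,6-trimethylpyridinium tetrafluoroborate, (Me2SiH)2O, PhCF3, rt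
Reagents that add atoms: none
Why: Cobalt-catalysed hydrogen-atom-transfer/radical-polar crossover hydroacyloxylation: hydrogen-atom transfer should be fastest at the 1,1-disubstituted alkene, the C2 carboxyl captures the tertiary cation equivalent at C6 in a 6-exo Markovnikov lactonisation, and because the tether reaches only one face the new quaternary centre (C5 of the bicycle, R) is set by the ring.

Step 19
Reactants: 25 silylated lactone
Product: 26 (2Z)-5-{(1R,2S,5R,9S)-2-hydroxy-9-[(3Z)-5-hydroxy-3-methylpent-3-en-1-yl]-5-methyl-7-oxo-6,8-dioxabicyclo[3.2.2]nonan-1-yl}-2-methylpent-2-en-1-yl acetate (CNP0174851.1)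
Conditions: HF·pyridine, pyridine, THF, 0 °C → rt
Reagents that add atoms: none
Why: Global fluoride desilylation removes both silyl ethers; the acetate and the bridged lactone are stable to buffered HF.

**Compound list**
1 | nerol, (2Z)-3,7-dimethylocta-2,6-dien-1-ol | CC(C)=CCC/C(C)=C\CO | starting material
2 | tert-butyl{[(2Z)-3,7-dimethylocta-2,6-dien-1-yl]oxy}diphenylsilane | CC(C)=CCC/C(C)=C\CO[Si](c1ccccc1)(c1ccccc1)C(C)(C)C | intermediate
3 | tert-butyl{[(2Z)-5-(3,3-dimethyloxiran-2-yl)-3-methylpent-2-en-1-yl]oxy}diphenylsilane (racemic) | CC1(C)OC1CC/C(C)=C\CO[Si](c1ccccc1)(c1ccccc1)C(C)(C)C | intermediate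
4 | (6Z)-8-[(tert-butyldiphenylsilyl)oxy]-2,6-dimethyloct-6-ene-2,3-diol (formed in the flask, not isolated) | CC(C)(O)C(O)CC/C(C)=C\CO[Si](c1ccccc1)(c1ccccc1)C(C)(C)C | intermediate
5 | (4Z)-6-[(tert-butyldiphenylsilyl)oxy]-4-methylhex-4-enal | O=CCC/C(C)=C\CO[Si](c1ccccc1)(c1ccccc1)C(C)(C)C | intermediate
6 | 5-chloropent-1-yne | C#CCCCCl | starting material
7 | (5-chloropent-1-en-2-yl)triethylsilane | C=C(CCCCl)[Si](CC)(CC)CC | intermediate
8 | triphenyl[4-(triethylsilyl)pent-4-en-1-yl]phosphonium iodide | C=C(CCC[P+](c1ccccc1)(c1ccccc1)c1ccccc1)[Si](CC)(CC)CC.[I-] | intermediate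
9 | 2-[(tert-butyldimethylsilyl)oxy]-N-methoxy-N-methylacetamide | CON(C)C(=O)CO[Si](C)(C)C(C)(C)C | starting material
10 | 1-[(tert-butyldimethylsilyl)oxy]hex-5-en-2-one | C=CCCC(=O)CO[Si](C)(C)C(C)(C)C | intermediate
11 | 1-[(tert-butyldimethylsilyl)oxy]-4-(1,2,4-trioxolan-3-yl)butan-2-one (ozonide, not isolated) | CC(C)(C)[Si](C)(C)OCC(=O)CCC1OCOO1 | intermediate
12 | 5-[(tert-butyldimethylsilyl)oxy]-4-oxopentanal | O=CCCC(=O)CO[Si](C)(C)C(C)(C)C | intermediate
13 | methyl (2Z)-7-[(tert-butyldimethylsilyl)oxy]-2-methyl-6-oxohept-2-enoate | COC(=O)/C(C)=C\CCC(=O)CO[Si](C)(C)C(C)(C)C | intermediate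
14 | triphenyl[4-(triethylsilyl)pent-4-en-1-ylidene]-λ5-phosphane (ylide, not isolated) | C=C(CCC=P(c1ccccc1)(c1ccccc1)c1ccccc1)[Si](CC)(CC)CC | intermediate
15 | methyl (2Z,6Z)-6-{[(tert-butyldimethylsilyl)oxy]methyl}-2-methyl-10-(triethylsilyl)undeca-2,6,10-trienoate | COC(=O)/C(C)=C\CC/C(CO[Si](C)(C)C(C)(C)C)=C/CCC(=C)[Si](CC)(CC)CC | intermediate
16 | methyl (2Z,6Z)-6-(hydroxymethyl)-2-methyl-10-(triethylsilyl)undeca-2,6,10-trienoate | COC(=O)/C(C)=C\CC/C(CO)=C/CCC(=C)[Si](CC)(CC)CC | intermediate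
17 | methyl (2Z)-5-{(2R,3S)-2-(hydroxymethyl)-3-[3-(triethylsilyl)but-3-en-1-yl]oxiran-2-yl}-2-methylpent-2-enoate | COC(=O)/C(C)=C\CC[C@]1(CO)O[C@H]1CCC(=C)[Si](CC)(CC)CC | intermediate
18 | methyl (2Z)-2-methyl-5-{(2R,3S)-3-[3-(triethylsilyl)but-3-en-1-yl]-2-{[(triethylsilyl)oxy]methyl}oxiran-2-yl}pent-2-enoate | COC(=O)/C(C)=C\CC[C@]1(CO[Si](CC)(CC)CC)O[C@H]1CCC(=C)[Si](CC)(CC)CC | intermediate
19 | methyl (2Z)-5-[(4S)-2-{(3Z)-5-[(tert-butyldiphenylsilyl)oxy]-3-methylpent-3-en-1-yl}-4-{(1S)-4-(triethylsilyl)-1-[(triethylsilyl)oxy]pent-4-en-1-yl}-1,3-dioxolan-4-yl]-2-methylpent-2-enoate (acetal carbon as either epimer, not isolated) | COC(=O)/C(C)=C\CC[C@]1(COC(CC/C(C)=C\CO[Si](c2ccccc2)(c2ccccc2)C(C)(C)C)O1)[C@@H](O[Si](CC)(CC)CC)CCC(=C)[Si](CC)(CC)CC | intermediate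
20 | methyl (2Z)-5-[(2S,3S,7S)-7-{(3Z)-5-[(tert-butyldiphenylsilyl)oxy]-3-methylpent-3-en-1-yl}-6-methylidene-3-[(triethylsilyl)oxy]-2-{[(triethylsilyl)oxy]methyl}oxepan-2-yl]-2-methylpent-2-enoate | COC(=O)/C(C)=C\CC[C@@]1(CO[Si](CC)(CC)CC)O[C@@H](CC/C(C)=C\CO[Si](c2ccccc2)(c2ccccc2)C(C)(C)C)C(=C)CC[C@@H]1O[Si](CC)(CC)CC | intermediate
21 | (2Z)-5-[(2S,3S,7S)-7-{(3Z)-5-[(tert-butyldiphenylsilyl)oxy]-3-methylpent-3-en-1-yl}-6-methylidene-3-[(triethylsilyl)oxy]-2-{[(triethylsilyl)oxy]methyl}oxepan-2-yl]-2-methylpent-2-en-1-ol | OC/C(C)=C\CC[C@@]1(CO[Si](CC)(CC)CC)O[C@@H](CC/C(C)=C\CO[Si](c2ccccc2)(c2ccccc2)C(C)(C)C)C(=C)CC[C@@H]1O[Si](CC)(CC)CC | intermediate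
22 | (2Z)-5-[(2S,3S,7S)-7-{(3Z)-5-[(tert-butyldiphenylsilyl)oxy]-3-methylpent-3-en-1-yl}-6-methylidene-3-[(triethylsilyl)oxy]-2-{[(triethylsilyl)oxy]methyl}oxepan-2-yl]-2-methylpent-2-en-1-yl acetate | CC(=O)OC/C(C)=C\CC[C@@]1(CO[Si](CC)(CC)CC)O[C@@H](CC/C(C)=C\CO[Si](c2ccccc2)(c2ccccc2)C(C)(C)C)C(=C)CC[C@@H]1O[Si](CC)(CC)CC | intermediate
23 | (2Z)-5-[(2R,3S,7S)-7-{(3Z)-5-[(tert-butyldiphenylsilyl)oxy]-3-methylpent-3-en-1-yl}-2-formyl-6-methylidene-3-[(triethylsilyl)oxy]oxepan-2-yl]-2-methylpent-2-en-1-yl acetate | CC(=O)OC/C(C)=C\CC[C@@]1(C=O)O[C@@H](CC/C(C)=C\CO[Si](c2ccccc2)(c2ccccc2)C(C)(C)C)C(=C)CC[C@@H]1O[Si](CC)(CC)CC | intermediate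
24 | (2R,3S,7S)-2-[(3Z)-5-(acetyloxy)-4-methylpent-3-en-1-yl]-7-{(3Z)-5-[(tert-butyldiphenylsilyl)oxy]-3-methylpent-3-en-1-yl}-6-methylidene-3-[(triethylsilyl)oxy]oxepane-2-carboxylic acid | CC(=O)OC/C(C)=C\CC[C@@]1(C(=O)O)O[C@@H](CC/C(C)=C\CO[Si](c2ccccc2)(c2ccccc2)C(C)(C)C)C(=C)CC[C@@H]1O[Si](CC)(CC)CC | intermediate
25 | (2Z)-5-[(1R,2S,5R,9S)-9-{(3Z)-5-[(tert-butyldiphenylsilyl)oxy]-3-methylpent-3-en-1-yl}-5-methyl-7-oxo-2-[(triethylsilyl)oxy]-6,8-dioxabicyclo[3.2.2]nonan-1-yl]-2-methylpent-2-en-1-yl acetate | CC(=O)OC/C(C)=C\CC[C@@]12O[C@@H](CC/C(C)=C\CO[Si](c3ccccc3)(c3ccccc3)C(C)(C)C)[C@@](C)(CC[C@@H]1O[Si](CC)(CC)CC)OC2=O | intermediate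
26 | (2Z)-5-{(1R,2S,5R,9S)-2-hydroxy-9-[(3Z)-5-hydroxy-3-methylpent-3-en-1-yl]-5-methyl-7-oxo-6,8-dioxabicyclo[3.2.2]nonan-1-yl}-2-methylpent-2-en-1-yl acetate | CC(=O)OC/C(C)=C\CC[C@@]12O[C@@H](CC/C(C)=C\CO)[C@@](C)(CC[C@@H]1O)OC2=O | target

**Step count and risks**
Total: 19 steps. Longest linear sequence: 14 steps (steps 6 to 19, from 9).

Steps most likely to fail:

Step 13 (proposed new method). What may go wrong: ionisation or rearrangement of the silyl-activated epoxide before the acetal relay, scrambling of the acetal onto the C3 oxygen (which would open a six-membered closure), or poor facial selectivity in the C–C closure at C7. Fallback with known reactions, run separately: setting out from epoxy alcohol 17 and aldehyde 5, a BF3·OEt2-catalysed acetalisation (opening of the 2,3-epoxy alcohol at C2 by the hemiacetal hydroxyl) should give the hydroxy dioxolane F1. Silylation of F1 (Et3SiOTf, 2,6-lutidine, CH2Cl2, −78 °C) gives 19, now isolated and purified as one regioisomer. A separate vinylsilane-terminated acetal cyclisation of 19 (stoichiometric Et3SiOTf, CH2Cl2, −78 °C) then comes back to the route at 20.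

Step 18. What may go wrong: hydrogen-atom transfer to one of the trisubstituted alkenes, or capture of the tertiary cation equivalent by the neighbouring silyl ether oxygen (transannular ether formation with loss of the silyl group) instead of by the carboxyl group. Fallback: setting out from 24, iodolactonisation (I2, NaHCO3, MeCN, 0 °C), in which the carboxylate is the only competent internal nucleophile, should give the iodomethyl lactone F2; radical deiodination (Bu3SnH, AIBN, benzene, 80 °C) comes back to the route at 25.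

Step 16. What may go wrong: incomplete cleavage of the hindered neopentyl silyl ether, or loss of the secondary silyl ether under the acidic Swern regime. Fallback: setting out from 22, selective methanolysis of the primary triethylsilyl ether (pyridinium p-toluenesulfonate, MeOH/CH2Cl2, 0 °C) should give the primary alcohol F3; Dess–Martin oxidation (NaHCO3, CH2Cl2, rt) comes back to the route at 23.

Further compounds
F1 | step 13 | methyl (2Z)-5-[(4S)-2-{(3Z)-5-[(tert-butyldiphenylsilyl)oxy]-3-methylpent-3-en-1-yl}-4-[(1S)-1-hydroxy-4-(triethylsilyl)pent-4-en-1-yl]-1,3-dioxolan-4-yl]-2-methylpent-2-enoate | COC(=O)/C(C)=C\CC[C@]1(COC(CC/C(C)=C\CO[Si](c2ccccc2)(c2ccccc2)C(C)(C)C)O1)[C@@H](O)CCC(=C)[Si](CC)(CC)CC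
F2 | step 18 | (2Z)-5-[(1R,2S,5R,9S)-9-{(3Z)-5-[(tert-butyldiphenylsilyl)oxy]-3-methylpent-3-en-1-yl}-5-(iodomethyl)-7-oxo-2-[(triethylsilyl)oxy]-6,8-dioxabicyclo[3.2.2]nonan-1-yl]-2-methylpent-2-en-1-yl acetate | CC(=O)OC/C(C)=C\CC[C@@]12O[C@@H](CC/C(C)=C\CO[Si](c3ccccc3)(c3ccccc3)C(C)(C)C)[C@@](CI)(CC[C@@H]1O[Si](CC)(CC)CC)OC2=O
F3 | step 16 | (2Z)-5-[(2S,3S,7S)-7-{(3Z)-5-[(tert-butyldiphenylsilyl)oxy]-3-methylpent-3-en-1-yl}-2-(hydroxymethyl)-6-methylidene-3-[(triethylsilyl)oxy]oxepan-2-yl]-2-methylpent-2-en-1-yl acetate | CC(=O)OC/C(C)=C\CC[C@@]1(CO)O[C@@H](CC/C(C)=C\CO[Si](c2ccccc2)(c2ccccc2)C(C)(C)C)C(=C)CC[C@@H]1O[Si](CC)(CC)CC
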